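**Retrosynthetic overview**
1. 29 ⇐ 28 (O9–Si cleavage) ⇐ acyclic ynal 27. A new Ni(0)-catalysed reductive endo-macrocyclisation forms C9–C10, closes the ten-membered carbocycle, and sets the E-C1=C10 alkene and C9 in one step.
2. 27 ⇐ 23. OH-directed epoxidation under A1,3 control builds the C4–C5 oxirane on the open chain. O6 acetylation and oxidative unmasking of C9 follow.
3. 23 ⇐ β-hydroxy enone 21 + tiglaldehyde 22. An Evans–Tishchenko reduction sets C6 (1,3-anti) and places the tiglate on O8.
4. 21 ⇐ Weinreb amide 18 + alkenyl iodide 7 (C5–C6). 18 ⇐ Evans syn aldol of 14 with 11 (C7–C8, sets C7 and C8). 7 ⇐ carboalumination of diyne 5 (fixes the E-C4=C5 geometry).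
5. Ring order: oxirane first (step 11), ten-membered carbocycle last (step 14).

Assumption: the acyl group C/C=C(\C)C(=O)O is read as (E)-2-methylbut-2-enoate (tiglate); germacrane numbering is used (C1=C10 alkene, C4–C5 oxirane, C6 OAc, C7 i-Pr, C8 O-tigloyl, C9 OH; target = 4R,5R,6S,7S,8S,9R); CIP letters at C6/C7 that differ between intermediates come from priority changes only, never from inversion; 1, 2, 8, 12, 13 and 22 are taken as commercial.

**Step 1**
Reactants: 1 1-(trimethylsilyl)propyne; 2 1-bromobut-2-yne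
Product: 4 trimethyl(hepta-1,5-diyn-1-yl)silane, via 3-(trimethylsilyl)prop-2-ynyllithium 3 (not isolated)
Conditions: 1, n-BuLi, THF, −78 to −20 °C; then 2, −78 °C to rt
Reagents that add atoms: none
Why: Carbanion SN2 alkylation, in which the silyl-capped propargyllithium attacks the primary propargylic bromide through its CH2 terminus and joins C2–C3 to give the 1,5-diyne (no stereocentre involved).

**Step 2**
Reactants: 4 trimethyl(hepta-1,5-diyn-1-yl)silane
Product: 5 hepta-1,5-diyne
Conditions: K2CO3 (0.2 equiv), MeOH, rt; extracted into CH2Cl2 and used as a dried solution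
Reagents that add atoms: none
Why: Base-catalysed methanolytic protodesilylation cleaves only the alkynyl C–Si bond and frees the terminal alkyne.

**Step 3**
Reactants: 5 hepta-1,5-diyne
Product: 7 (E)-1-iodo-2-methylhept-1-en-5-yne, via alkenyldimethylalane 6 (not isolated)
Conditions: Me3Al (2 equiv), Cp2ZrCl2 (20 mol %), CH2Cl2, 0 °C to rt; then I2, THF, −30 °C
Reagents that add atoms: trimethylaluminium C[Al](C)C; iodine II
Why: Negishi Zr-catalysed carboalumination adds Me–Al syn and far faster to the terminal than to the internal alkyne, and iodinolysis with retention fixes the E-C4=C5 geometry that later becomes the trans-oxirane.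

**Step 4**
Reactants: 8 (Z)-but-2-ene-1,4-diol
Product: 9 (Z)-1,4-bis(triethylsilyloxy)but-2-ene
Conditions: TESCl (2.1 equiv), imidazole, CH2Cl2, 0 °C
Reagents that add atoms: chlorotriethylsilane CC[Si](Cl)(CC)CC
Why: Imidazole-promoted silyl ether formation on two unhindered primary alcohols is quantitative.

**Step 5**
Reactants: 9 (Z)-1,4-bis(triethylsilyloxy)but-2-ene
Product: 11 2-(triethylsilyloxy)acetaldehyde, via secondary ozonide 10 (not isolated)
Conditions: O3, CH2Cl2, −78 °C; then Me2S, −78 °C to rt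
Reagents that add atoms: ozone [O-][O+]=O
Why: Ozonolysis with reductive work-up cleaves the symmetric alkene into two equivalents of the C8–C9 aldehyde under neutral conditions that keep the TES ether.

**Step 6**
Reactants: 12 (S)-4-benzyloxazolidin-2-one; 13 3-methylbutanoyl chloride
Product: 14 (S)-4-benzyl-3-(3-methylbutanoyl)oxazolidin-2-one
Conditions: Et3N, DMAP (10 mol %), CH2Cl2, 0 °C to rt
Reagents that add atoms: none
Why: DMAP-catalysed N-acylation of the auxiliary by the acid chloride is a routine, high-yielding reaction.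

**Step 7**
Reactants: 14 (S)-4-benzyl-3-(3-methylbutanoyl)oxazolidin-2-one; 11 2-(triethylsilyloxy)acetaldehyde
Product: 17 (S)-4-benzyl-3-[(2S,3S)-3-hydroxy-2-(propan-2-yl)-4-(triethylsilyloxy)butanoyl]oxazolidin-2-one, via boron enolate 15 (not isolated), via boron aldolate 16 (not isolated)
Conditions: Bu2BOTf, Et3N, CH2Cl2, 0 °C; 11, −78 to 0 °C; then pH 7 buffer, MeOH, 30% H2O2, 0 °C
Reagents that add atoms: none
Why: In the Evans syn aldol the Z-boron enolate reacts through a dipole-minimised Zimmerman–Traxler chair on the face away from the benzyl group, forming C7–C8 and setting C7 (S) and C8 (S) in the required 7,8-syn relation.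

**Step 8**
Reactants: 17 (S)-4-benzyl-3-[(2S,3S)-3-hydroxy-2-(propan-2-yl)-4-(triethylsilyloxy)butanoyl]oxazolidin-2-one
Product: 18 (2S,3S)-3-hydroxy-N-methoxy-N-methyl-2-(propan-2-yl)-4-(triethylsilyloxy)butanamide
Conditions: MeONHMe·HCl, Me3Al, THF/CH2Cl2, −10 °C to rt; Rochelle salt work-up
Reagents that add atoms: N,O-dimethylhydroxylamine hydrochloride CNOC.Cl
Why: Aluminium-amide (Weinreb) transamidation, assisted by the free β-hydroxyl, selectively cleaves the exocyclic imide carbonyl without epimerising C7 and releases the auxiliary.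

**Step 9**
Reactants: 18 (2S,3S)-3-hydroxy-N-methoxy-N-methyl-2-(propan-2-yl)-4-(triethylsilyloxy)butanamide; 7 (E)-1-iodo-2-methylhept-1-en-5-yne
Product: 21 (2S,3S,5E)-2-hydroxy-6-methyl-3-(propan-2-yl)-1-(triethylsilyloxy)undec-5-en-9-yn-4-one, via alkenyllithium 19 (not isolated), via chloromagnesium alkoxide 20 (not isolated)
Conditions: 7 (1.3 equiv), t-BuLi (2.6 equiv), Et2O, −78 °C; separately 18, i-PrMgCl (1.0 equiv), THF, −20 °C; combine, −78 to −20 °C; aq NH4Cl
Reagents that add atoms: none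
Why: Stereoretentive lithium–iodine exchange followed by Weinreb ketone synthesis forms C5–C6 with a single addition, and masking O8 as its magnesium alkoxide saves alkenyllithium and suppresses retro-aldol and silyl migration.

**Step 10**
Reactants: 21 (2S,3S,5E)-2-hydroxy-6-methyl-3-(propan-2-yl)-1-(triethylsilyloxy)undec-5-en-9-yn-4-one; 22 (E)-2-methylbut-2-enal
Product: 23 (2S,3R,4R,5E)-4-hydroxy-6-methyl-3-(propan-2-yl)-1-(triethylsilyloxy)undec-5-en-9-yn-2-yl (E)-2-methylbut-2-enoate
Conditions: SmI2 (30 mol %, premixed with 22), 22 (6 equiv), THF, −10 °C, dark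
Reagents that add atoms: none
Why: In the Evans–Tishchenko reduction the Sm(III)-bound hemiacetal formed from O8 and 22 passes its hydride intramolecularly to C6 through a chair-like bicyclic transition state, which sets the 6,8-anti carbinol (the target's C6 configuration, labelled 4R here), leaves the tiglate on O8 and leaves O6 free.

**Step 11**
Reactants: 23 (2S,3R,4R,5E)-4-hydroxy-6-methyl-3-(propan-2-yl)-1-(triethylsilyloxy)undec-5-en-9-yn-2-yl (E)-2-methylbut-2-enoate
Product: 24 (2S,3R,4S,5R,6R)-5,6-epoxy-4-hydroxy-6-methyl-3-(propan-2-yl)-1-(triethylsilyloxy)undec-9-yn-2-yl (E)-2-methylbut-2-enoate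
Conditions: m-CPBA (1.1 equiv), NaHCO3, CH2Cl2, −20 to 0 °C
Reagents that add atoms: 3-chloroperoxybenzoic acid OOC(=O)c1cccc(Cl)c1
Why: In this Henbest hydroxyl-directed epoxidation the C4 methyl cis to C6 forces H6 into the alkene plane (A1,3 strain), so the H-bonded peracid attacks the face bearing O6 and remote from bulky C7 to give the threo (germacrane 4R,5R) trans-oxirane, while the electron-poor tiglate and the alkyne stay untouched.

**Step 12**
Reactants: 24 (2S,3R,4S,5R,6R)-5,6-epoxy-4-hydroxy-6-methyl-3-(propan-2-yl)-1-(triethylsilyloxy)undec-9-yn-2-yl (E)-2-methylbut-2-enoate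
Product: 25 (2S,3S,4S,5R,6R)-4-acetoxy-5,6-epoxy-6-methyl-3-(propan-2-yl)-1-(triethylsilyloxy)undec-9-yn-2-yl (E)-2-methylbut-2-enoate
Conditions: Ac2O, pyridine, DMAP (5 mol %), CH2Cl2, 0 °C to rt
Reagents that add atoms: acetic anhydride CC(=O)OC(C)=O
Why: DMAP-catalysed acetylation caps the only free hydroxyl (O6) under weakly basic conditions that cause neither Payne rearrangement nor acyl shift.

**Step 13**
Reactants: 25 (2S,3S,4S,5R,6R)-4-acetoxy-5,6-epoxy-6-methyl-3-(propan-2-yl)-1-(triethylsilyloxy)undec-9-yn-2-yl (E)-2-methylbut-2-enoate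
Product: 27 (2S,3R,4S,5R,6R)-4-acetoxy-5,6-epoxy-6-methyl-1-oxo-3-(propan-2-yl)undec-9-yn-2-yl (E)-2-methylbut-2-enoate, via alkoxysulfonium chloride 26 (not isolated)
Conditions: (COCl)2 (4 equiv), DMSO (8 equiv), CH2Cl2, −78 to −40 °C; then Et3N, −78 to −20 °C; used crude
Reagents that add atoms: none
Why: Swern oxidation applied directly to the primary TES ether (oxidative desilylation) gives the C9 aldehyde without ever freeing a primary alcohol next to the O8 tiglate, so no 8→9 acyl shift can occur, and the cold amine step protects C8 from epimerisation.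

**Step 14**
Reactants: 27 (2S,3R,4S,5R,6R)-4-acetoxy-5,6-epoxy-6-methyl-1-oxo-3-(propan-2-yl)undec-9-yn-2-yl (E)-2-methylbut-2-enoate
Product: 28 (1(10)E,4R,5R,6S,7R,8S,9R)-6-acetoxy-4,5-epoxy-9-(triethylsilyloxy)germacr-1(10)-en-8-yl (E)-2-methylbut-2-enoate
Conditions: Ni(cod)2 (20 mol %), IMes (1,3-dimesitylimidazol-2-ylidene, 20 mol %), Et3SiH (3 equiv), THF, 25 °C, 27 added by syringe pump over 12 h (final 2 mM); Et3N-deactivated silica
Reagents that add atoms: triethylsilane CC[SiH](CC)CC
Why: Proposed new method: silane-terminated Ni(0)/NHC reductive ynal cyclisation, so far shown for small rings and large macrocycles but not for endo closure of a ten-membered (E)-cycloalkene carrying an oxirane and an enoate, should proceed by oxidative cyclisation of Ni(0) with the C1≡C10 alkyne and the C9 aldehyde to an oxanickelacyclopentene in which the compact IMes lets the tether-bearing C1 sit on nickel so that the methyl-bearing C10 bonds to C9 (endo, ten-membered), then Si–H σ-bond metathesis at Ni–O and C–H reductive elimination place H on C1 syn to C9 (hence the E alkene) and cap O9 as its TES ether (no alkoxide, so no acyl shift), with the aldehyde face fixed by a polar Felkin–Anh arrangement in which C8–O lies perpendicular to C=O (8,9-anti, 9R) and the trans-oxirane plus the three contiguous branched centres pre-folding the seven-atom tether; the closest known reaction type is the nickel-catalysed reductive aldehyde–alkyne coupling/macrocyclisation.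

**Step 15**
Reactants: 28 (1(10)E,4R,5R,6S,7R,8S,9R)-6-acetoxy-4,5-epoxy-9-(triethylsilyloxy)germacr-1(10)-en-8-yl (E)-2-methylbut-2-enoate
Product: 29 (1(10)E,4R,5R,6S,7S,8S,9R)-6-acetoxy-4,5-epoxy-9-hydroxygermacr-1(10)-en-8-yl (E)-2-methylbut-2-enoate
Conditions: HF·pyridine, excess pyridine, THF, 0 °C; neutral work-up
Reagents that add atoms: none
Why: Pyridine-buffered fluoride desilylation removes the labile secondary TES ether without the acid that would trigger transannular oxirane–alkene cyclisation or the base that would move the tiglate, and no stereocentre is touched.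

**Compound list**
1 | 1-(trimethylsilyl)propyne | CC#C[Si](C)(C)C | starting material
2 | 1-bromobut-2-yne | CC#CCBr | starting material
3 | 3-(trimethylsilyl)prop-2-ynyllithium (not isolated) | [Li]CC#C[Si](C)(C)C | intermediate
4 | trimethyl(hepta-1,5-diyn-1-yl)silane | CC#CCCC#C[Si](C)(C)C | intermediate
5 | hepta-1,5-diyne | CC#CCCC#C | intermediate
6 | dimethyl[(E)-2-methylhept-1-en-5-yn-1-yl]alane (not isolated) | CC#CCC/C(C)=C/[Al](C)C | intermediate
7 | (E)-1-iodo-2-methylhept-1-en-5-yne | CC#CCC/C(C)=C/I | intermediate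
8 | (Z)-but-2-ene-1,4-diol | OC/C=C\CO | starting material
9 | (Z)-1,4-bis(triethylsilyloxy)but-2-ene | CC[Si](CC)(CC)OC/C=C\CO[Si](CC)(CC)CC | intermediate
10 | 3,5-bis[(triethylsilyloxy)methyl]-1,2,4-trioxolane (secondary ozonide; not isolated) | CC[Si](CC)(CC)OCC1OOC(CO[Si](CC)(CC)CC)O1 | intermediate
11 | 2-(triethylsilyloxy)acetaldehyde | CC[Si](CC)(CC)OCC=O | intermediate
12 | (S)-4-benzyloxazolidin-2-one | O=C1N[C@@H](Cc2ccccc2)CO1 | starting material
13 | 3-methylbutanoyl chloride | CC(C)CC(=O)Cl | starting material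
14 | (S)-4-benzyl-3-(3-methylbutanoyl)oxazolidin-2-one | CC(C)CC(=O)N1[C@@H](Cc2ccccc2)COC1=O | intermediate
15 | (Z)-dibutylboron enolate of 14 (not isolated) | CCCCB(CCCC)O/C(=C\C(C)C)N1[C@@H](Cc2ccccc2)COC1=O | intermediate
16 | O-dibutylboryl aldolate of 17 (not isolated) | CC[Si](CC)(CC)OC[C@@H](OB(CCCC)CCCC)[C@H](C(C)C)C(=O)N1[C@@H](Cc2ccccc2)COC1=O | intermediate
17 | (S)-4-benzyl-3-[(2S,3S)-3-hydroxy-2-(propan-2-yl)-4-(triethylsilyloxy)butanoyl]oxazolidin-2-one | CC[Si](CC)(CC)OC[C@@H](O)[C@H](C(C)C)C(=O)N1[C@@H](Cc2ccccc2)COC1=O | intermediate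
18 | (2S,3S)-3-hydroxy-N-methoxy-N-methyl-2-(propan-2-yl)-4-(triethylsilyloxy)butanamide | CC[Si](CC)(CC)OC[C@@H](O)[C@H](C(C)C)C(=O)N(C)OC | intermediate
19 | (E)-2-methylhept-1-en-5-yn-1-yllithium (not isolated) | CC#CCC/C(C)=C/[Li] | intermediate
20 | chloromagnesium alkoxide of 18 (not isolated) | CC[Si](CC)(CC)OC[C@@H](O[Mg]Cl)[C@H](C(C)C)C(=O)N(C)OC | intermediate
21 | (2S,3S,5E)-2-hydroxy-6-methyl-3-(propan-2-yl)-1-(triethylsilyloxy)undec-5-en-9-yn-4-one | CC[Si](CC)(CC)OC[C@@H](O)[C@H](C(C)C)C(=O)/C=C(\C)CCC#CC | intermediate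
22 | (E)-2-methylbut-2-enal (tiglaldehyde) | C/C=C(\C)C=O | starting material
23 | (2S,3R,4R,5E)-4-hydroxy-6-methyl-3-(propan-2-yl)-1-(triethylsilyloxy)undec-5-en-9-yn-2-yl (E)-2-methylbut-2-enoate | CC[Si](CC)(CC)OC[C@@H](OC(=O)/C(C)=C/C)[C@H](C(C)C)[C@H](O)/C=C(\C)CCC#CC | intermediate
24 | (2S,3R,4S,5R,6R)-5,6-epoxy-4-hydroxy-6-methyl-3-(propan-2-yl)-1-(triethylsilyloxy)undec-9-yn-2-yl (E)-2-methylbut-2-enoate | CC[Si](CC)(CC)OC[C@@H](OC(=O)/C(C)=C/C)[C@H](C(C)C)[C@H](O)[C@H]1O[C@]1(C)CCC#CC | intermediate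
25 | (2S,3S,4S,5R,6R)-4-acetoxy-5,6-epoxy-6-methyl-3-(propan-2-yl)-1-(triethylsilyloxy)undec-9-yn-2-yl (E)-2-methylbut-2-enoate | CC[Si](CC)(CC)OC[C@@H](OC(=O)/C(C)=C/C)[C@H](C(C)C)[C@H](OC(C)=O)[C@H]1O[C@]1(C)CCC#CC | intermediate
26 | dimethyl(alkoxy)sulfonium chloride of the C9 oxygen of 25 (TES replaced by SMe2+; not isolated) | C[S+](C)OC[C@@H](OC(=O)/C(C)=C/C)[C@H](C(C)C)[C@H](OC(C)=O)[C@H]1O[C@]1(C)CCC#CC.[Cl-] | intermediate
27 | (2S,3R,4S,5R,6R)-4-acetoxy-5,6-epoxy-6-methyl-1-oxo-3-(propan-2-yl)undec-9-yn-2-yl (E)-2-methylbut-2-enoate | O=C[C@@H](OC(=O)/C(C)=C/C)[C@H](C(C)C)[C@H](OC(C)=O)[C@H]1O[C@]1(C)CCC#CC | intermediate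
28 | (1(10)E,4R,5R,6S,7R,8S,9R)-6-acetoxy-4,5-epoxy-9-(triethylsilyloxy)germacr-1(10)-en-8-yl (E)-2-methylbut-2-enoate | C/C=C(\C)C(=O)O[C@H]1[C@H](C(C)C)[C@H](OC(C)=O)[C@H]2O[C@]2(C)CC/C=C(\C)[C@H]1O[Si](CC)(CC)CC | intermediate
29 | (1(10)E,4R,5R,6S,7S,8S,9R)-6-acetoxy-4,5-epoxy-9-hydroxygermacr-1(10)-en-8-yl (E)-2-methylbut-2-enoate (CNP0163041.1) | C/C=C(\C)C(=O)O[C@H]1[C@H](C(C)C)[C@H](OC(C)=O)[C@H]2O[C@]2(C)CC/C=C(\C)[C@H]1O | target

**Total step count:** 15.
**Longest linear sequence:** 11 steps (8 → 9 → 11 → 17 → 18 → 21 → 23 → 24 → 25 → 27 → 28 → 29; steps 4, 5, 7–15).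

**Three steps most likely to fail**

1. **Step 14 (the proposed new method).** Risks:
   - strain and entropy of the medium ring;
   - exo closure to a nine-membered ring, or oligomerisation;
   - aldehyde or alkyne hydrosilylation;
   - nickel binding to the tiglate or opening the oxirane;
   - insufficient facial control at C9.

   The fallback uses known chemistry only. It sets out from 25 and comes back to the route at 29. Palladium-catalysed syn-hydrostannation of the methyl alkyne (Bu3SnH, PdCl2(PPh3)2, THF, 0 °C, regioisomers separated on silica) gives the (E)-C10-alkenylstannane F1. Iododestannylation with retention (I2, CH2Cl2, 0 °C) gives the (E)-alkenyl iodide F2. The Swern oxidative desilylation of step 13 then passes through the alkoxysulfonium chloride F3 to the iodo aldehyde F4. Nozaki–Hiyama–Kishi macrocyclisation (CrCl2, 1 mol % NiCl2, DMSO/THF, 3 mM, rt) closes C9–C10 with retention of the alkene geometry and Felkin-type 8,9-anti selectivity. This delivers 29 directly, so 27, 28 and step 15 are bypassed.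

2. **Step 10.** Conjugated, α-branched enals are unusual hydride donors in the Evans–Tishchenko reaction. Hemiacetal formation may be slow, 22 may be consumed by pinacol or Tishchenko self-reaction, and the ester may drift from O8 to O6. The fallback separates acylation from reduction. It sets out from 21 and comes back at 23. O8 is acylated with tigloyl chloride (pyridine, catalytic DMAP, CH2Cl2, 0 °C, kept cold to avoid β-elimination) to give the β-tigloyloxy enone F5. Reagent-controlled 1,2-reduction follows ((R)-Me-CBS, catecholborane, toluene, −78 °C, with the alkenyl arm assumed to act as the large group; this assignment is uncertain because C7 is heavily branched). It passes through the catecholborate ester F6, which is hydrolysed on work-up to 23.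

3. **Step 11.** This is the only acyclic substrate-controlled stereo-induction in the route. An internal O6–H···O=C(tiglate) hydrogen bond could weaken peracid direction and erode the threo selectivity. The acid by-product also threatens the TES ether and the epoxy alcohol. The fallback switches to reagent control and reverses the order of events. It sets out from 23 and comes back at 25. Acetylation (Ac2O, pyridine, DMAP) gives the allylic acetate F7. Shi epoxidation with the D-fructose-derived ketone (Oxone, K2CO3, MeCN/dimethoxymethane/aqueous borate buffer, 0 °C) attacks only the electron-rich E-trisubstituted alkene on its (R,R)-face and gives 25 directly, bypassing 24.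

**Further compounds**
F1 | step 14 | (2S,3S,4S,5R,6R,9E)-4-acetoxy-5,6-epoxy-6-methyl-3-(propan-2-yl)-10-(tributylstannyl)-1-(triethylsilyloxy)undec-9-en-2-yl (E)-2-methylbut-2-enoate | CC[Si](CC)(CC)OC[C@@H](OC(=O)/C(C)=C/C)[C@H](C(C)C)[C@H](OC(C)=O)[C@H]1O[C@]1(C)CC/C=C(\C)[Sn](CCCC)(CCCC)CCCC
F2 | step 14 | (2S,3S,4S,5R,6R,9E)-4-acetoxy-5,6-epoxy-10-iodo-6-methyl-3-(propan-2-yl)-1-(triethylsilyloxy)undec-9-en-2-yl (E)-2-methylbut-2-enoate | CC[Si](CC)(CC)OC[C@@H](OC(=O)/C(C)=C/C)[C@H](C(C)C)[C@H](OC(C)=O)[C@H]1O[C@]1(C)CC/C=C(\C)I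
F3 | step 14 | dimethyl(alkoxy)sulfonium chloride of the C9 oxygen of F2 (TES replaced by SMe2+) | C[S+](C)OC[C@@H](OC(=O)/C(C)=C/C)[C@H](C(C)C)[C@H](OC(C)=O)[C@H]1O[C@]1(C)CC/C=C(\C)I.[Cl-]
F4 | step 14 | (2S,3R,4S,5R,6R,9E)-4-acetoxy-5,6-epoxy-10-iodo-6-methyl-1-oxo-3-(propan-2-yl)undec-9-en-2-yl (E)-2-methylbut-2-enoate | O=C[C@@H](OC(=O)/C(C)=C/C)[C@H](C(C)C)[C@H](OC(C)=O)[C@H]1O[C@]1(C)CC/C=C(\C)I
F5 | step 10 | (2S,3S,5E)-6-methyl-4-oxo-3-(propan-2-yl)-1-(triethylsilyloxy)undec-5-en-9-yn-2-yl (E)-2-methylbut-2-enoate | CC[Si](CC)(CC)OC[C@@H](OC(=O)/C(C)=C/C)[C@H](C(C)C)C(=O)/C=C(\C)CCC#CC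
F6 | step 10 | O6-(1,3,2-benzodioxaborol-2-yl) ether of 23 | CC[Si](CC)(CC)OC[C@@H](OC(=O)/C(C)=C/C)[C@H](C(C)C)[C@H](OB1Oc2ccccc2O1)/C=C(\C)CCC#CC
F7 | step 11 | (2S,3R,4R,5E)-4-acetoxy-6-methyl-3-(propan-2-yl)-1-(triethylsilyloxy)undec-5-en-9-yn-2-yl (E)-2-methylbut-2-enoate | CC[Si](CC)(CC)OC[C@@H](OC(=O)/C(C)=C/C)[C@H](C(C)C)[C@H](OC(C)=O)/C=C(\C)CCC#CC
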